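**Assumption:** the target has no stereocentre and its diaryl ether axis rotates freely, so it is achiral; the structure as drawn is the only species to make.

## Retrosynthetic overview

1. Target 15 comes from dibenzyl ether 14 by debenzylation; 14 comes from bis(coumarin-3-carboxylic acid) 13 by twofold protodecarboxylation.
2. Both pyranone rings are closed last and together: twofold Knoevenagel (aldol-type) condensation of bis-salicylaldehyde 10 with Meldrum's acid 11 makes the two C3–C4 bonds, followed by lactonisation.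
3. 10 comes from bisphenol 9 by twofold ortho-formylation; 9 comes from dialdehyde 7 by twofold Baeyer–Villiger oxidation, so each formyl group of 7 is a latent lactone oxygen and fixes the regiochemistry.
4. The diaryl ether of 7 is made by SNAr of salicylaldehyde 5 on 2-fluoro-3-methoxybenzaldehyde 6.
5. 5 comes from 2,4-dihydroxybenzaldehyde 1 by benzylation, Baeyer–Villiger oxidation and ortho-formylation; both benzene rings are bought.

## Route

Step 1
Reactants: 1 2,4-dihydroxybenzaldehyde
Product: 2 2,4-bis(benzyloxy)benzaldehyde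
Conditions: BnBr (2.5 equiv), K2CO3, DMF, 70 °C
Reagents that add atoms: benzyl bromide, BrCc1ccccc1
Why: Williamson ether synthesis; excess halide and heat also alkylate the hydrogen-bonded 2-OH, and benzyl ethers survive every later step while staying cleavable beside a methyl ether.

Step 2
Reactants: 2 2,4-bis(benzyloxy)benzaldehyde
Product: 4 2,4-bis(benzyloxy)phenol, via aryl formate 3 (not isolated)
Conditions: mCPBA, CH2Cl2, 0 °C to rt; then K2CO3 (cat.), MeOH, rt
Reagents that add atoms: mCPBA, OOC(=O)c1cccc(Cl)c1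
Why: Baeyer–Villiger (Dakin-type) oxidation; the aryl group carrying ortho and para benzyloxy donors migrates in preference to hydride, and the formate is cleaved by methanolysis.

Step 3
Reactants: 4 2,4-bis(benzyloxy)phenol
Product: 5 3,5-bis(benzyloxy)-2-hydroxybenzaldehyde
Conditions: MgCl2, Et3N, (CH2O)n, MeCN, reflux; then 1 M HCl
Reagents that add atoms: paraformaldehyde (as formaldehyde), C=O
Why: Casnati–Skattebøl ortho-formylation; the magnesium phenoxide delivers formaldehyde only to the single free ortho position, and a second formaldehyde oxidises the benzylic alkoxide to the aldehyde.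

Step 4
Reactants: 5 3,5-bis(benzyloxy)-2-hydroxybenzaldehyde; 6 2-fluoro-3-methoxybenzaldehyde
Product: 7 3,5-bis(benzyloxy)-2-(2-formyl-6-methoxyphenoxy)benzaldehyde
Conditions: Cs2CO3, DMSO, 110 °C, N2
Reagents that add atoms: none
Why: SNAr; the ortho-formyl group of 6 stabilises the Meisenheimer intermediate and fluoride is the best leaving group, while the phenoxide of 5 is made nucleophilic by its ortho and para benzyloxy groups and the cesium counter-ion in DMSO.

Step 5
Reactants: 7 3,5-bis(benzyloxy)-2-(2-formyl-6-methoxyphenoxy)benzaldehyde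
Product: 9 3,5-bis(benzyloxy)-2-(2-hydroxy-6-methoxyphenoxy)phenol, via bis-formate 8 (not isolated)
Conditions: mCPBA (3 equiv), KH2PO4, CH2Cl2, 0 °C to rt; then K2CO3 (cat.), degassed MeOH, rt
Reagents that add atoms: mCPBA, OOC(=O)c1cccc(Cl)c1
Why: twofold Baeyer–Villiger oxidation of two ortho-aryloxybenzaldehydes; each aryl group migrates with the help of the ortho ether oxygen, so both carbons that activated or accompanied the SNAr become the future lactone oxygens.

Step 6
Reactants: 9 3,5-bis(benzyloxy)-2-(2-hydroxy-6-methoxyphenoxy)phenol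
Product: 10 4,6-bis(benzyloxy)-3-(3-formyl-2-hydroxy-6-methoxyphenoxy)-2-hydroxybenzaldehyde
Conditions: MgCl2 (6 equiv), Et3N (10 equiv), (CH2O)n (excess), MeCN, reflux; then 1 M HCl
Reagents that add atoms: paraformaldehyde (as formaldehyde), C=O
Why: twofold Casnati–Skattebøl ortho-formylation; each phenol has only one free ortho position (the other carries the ether oxygen), so chelation control puts each formyl group exactly where C4a of each coumarin must be.

Step 7
Reactants: 10 4,6-bis(benzyloxy)-3-(3-formyl-2-hydroxy-6-methoxyphenoxy)-2-hydroxybenzaldehyde; 11 Meldrum's acid (2.4 equiv)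
Product: 13 8-{[5,7-bis(benzyloxy)-3-carboxy-2-oxo-2H-chromen-8-yl]oxy}-7-methoxy-2-oxo-2H-chromene-3-carboxylic acid, via bis-alkylidene adduct 12 (not isolated)
Conditions: piperidinium acetate (cat.), EtOH, reflux
Reagents that add atoms: none
Why: twofold intermolecular Knoevenagel (aldol-type) condensation; the Meldrum's acid carbanion adds to each aldehyde and water is lost to form both C3–C4 bonds, then each neighbouring phenol opens the dioxanedione with loss of acetone to close the lactone, and no stereocentre is created.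

Step 8
Reactants: 13 8-{[5,7-bis(benzyloxy)-3-carboxy-2-oxo-2H-chromen-8-yl]oxy}-7-methoxy-2-oxo-2H-chromene-3-carboxylic acid
Product: 14 5,7-bis(benzyloxy)-8-[(7-methoxy-2-oxo-2H-chromen-8-yl)oxy]-2H-chromen-2-one
Conditions: Ag2CO3 (20 mol%), AcOH (10 mol%), DMSO, 120 °C
Reagents that add atoms: none
Why: silver-catalysed protodecarboxylation; the silver carboxylate next to the lactone carbonyl loses CO2 to a vinyl-silver species that is protonated by acetic acid, and benzyl ethers, methyl ether and lactones are inert under these conditions.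

Step 9
Reactants: 14 5,7-bis(benzyloxy)-8-[(7-methoxy-2-oxo-2H-chromen-8-yl)oxy]-2H-chromen-2-one
Product: 15 5,7-dihydroxy-8-[(7-methoxy-2-oxo-2H-chromen-8-yl)oxy]-2H-chromen-2-one
Conditions: BCl3 (6 equiv), pentamethylbenzene (6 equiv), CH2Cl2, −78 °C; then H2O
Reagents that add atoms: none
Why: Lewis-acid debenzylation with a cation scavenger; BCl3 ionises the benzyl–oxygen bonds at −78 °C and pentamethylbenzene traps the benzyl cation by Friedel–Crafts alkylation, leaving the aryl methyl ether, the diaryl ether and the coumarin C3–C4 double bonds intact.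

## Compound list

1 | 2,4-dihydroxybenzaldehyde | O=Cc1ccc(O)cc1O | starting material
2 | 2,4-bis(benzyloxy)benzaldehyde | O=Cc1ccc(OCc2ccccc2)cc1OCc1ccccc1 | intermediate
3 | 2,4-bis(benzyloxy)phenyl formate (not isolated) | O=COc1ccc(OCc2ccccc2)cc1OCc1ccccc1 | intermediate
4 | 2,4-bis(benzyloxy)phenol | Oc1ccc(OCc2ccccc2)cc1OCc1ccccc1 | intermediate
5 | 3,5-bis(benzyloxy)-2-hydroxybenzaldehyde | O=Cc1cc(OCc2ccccc2)cc(OCc2ccccc2)c1O | intermediate
6 | 2-fluoro-3-methoxybenzaldehyde | COc1cccc(C=O)c1F | starting material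
7 | 3,5-bis(benzyloxy)-2-(2-formyl-6-methoxyphenoxy)benzaldehyde | COc1cccc(C=O)c1Oc1c(C=O)cc(OCc2ccccc2)cc1OCc1ccccc1 | intermediate
8 | 2-[2,4-bis(benzyloxy)-6-(formyloxy)phenoxy]-3-methoxyphenyl formate (not isolated) | COc1cccc(OC=O)c1Oc1c(OC=O)cc(OCc2ccccc2)cc1OCc1ccccc1 | intermediate
9 | 3,5-bis(benzyloxy)-2-(2-hydroxy-6-methoxyphenoxy)phenol | COc1cccc(O)c1Oc1c(O)cc(OCc2ccccc2)cc1OCc1ccccc1 | intermediate
10 | 4,6-bis(benzyloxy)-3-(3-formyl-2-hydroxy-6-methoxyphenoxy)-2-hydroxybenzaldehyde | COc1ccc(C=O)c(O)c1Oc1c(O)c(C=O)c(OCc2ccccc2)cc1OCc1ccccc1 | intermediate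
11 | Meldrum's acid (2,2-dimethyl-1,3-dioxane-4,6-dione) | CC1(C)OC(=O)CC(=O)O1 | starting material
12 | bis-Knoevenagel adduct: 10 with each CHO replaced by a (2,2-dimethyl-4,6-dioxo-1,3-dioxan-5-ylidene)methyl group (not isolated) | COc1ccc(C=C2C(=O)OC(C)(C)OC2=O)c(O)c1Oc1c(O)c(C=C2C(=O)OC(C)(C)OC2=O)c(OCc2ccccc2)cc1OCc1ccccc1 | intermediate
13 | 8-{[5,7-bis(benzyloxy)-3-carboxy-2-oxo-2H-chromen-8-yl]oxy}-7-methoxy-2-oxo-2H-chromene-3-carboxylic acid | COc1ccc2cc(C(=O)O)c(=O)oc2c1Oc1c(OCc2ccccc2)cc(OCc2ccccc2)c2cc(C(=O)O)c(=O)oc12 | intermediate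
14 | 5,7-bis(benzyloxy)-8-[(7-methoxy-2-oxo-2H-chromen-8-yl)oxy]-2H-chromen-2-one | COc1ccc2ccc(=O)oc2c1Oc1c(OCc2ccccc2)cc(OCc2ccccc2)c2ccc(=O)oc12 | intermediate
15 | 5,7-dihydroxy-8-[(7-methoxy-2-oxo-2H-chromen-8-yl)oxy]-2H-chromen-2-one (CNP0305396.0, achiral) | COc1ccc2ccc(=O)oc2c1Oc1c(O)cc(O)c2ccc(=O)oc12 | target

## Summary

Total step count: 9. Longest linear sequence: 9 steps (1 to 15); fragments 6 and 11 are bought.

## Steps most likely to fail and their fallbacks

**Step 4 (SNAr to a diaryl ether with four ortho substituents).** The fallback sets out from 5 and comes back at 7. The ether is made by metal-free arylation with a diaryliodonium salt, which is much less sensitive to ortho crowding. Commercial 2-iodo-3-methoxybenzaldehyde (COc1cccc(C=O)c1I) is oxidised at iodine with mCPBA and TsOH·H2O in MeCN, and the trivalent iodine species is captured by 1,3,5-trimethoxybenzene to give (2-formyl-6-methoxyphenyl)(2,4,6-trimethoxyphenyl)iodonium tosylate F1. The potassium phenoxide of 5 (KOtBu, THF, 0 to 40 °C) then exchanges onto iodine and reductive elimination transfers the electron-poorer formyl-bearing aryl group, giving 7 and releasing the trimethoxyphenyl group as its iodide.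

**Step 5 (twofold Baeyer–Villiger oxidation; hydride migration to carboxylic acids may compete because each ring has only one ortho ether donor).** The fallback sets out from 7 and comes back at 9. Both formyl groups are turned into acetyl groups, for which only aryl migration is possible. MeMgBr (THF, 0 °C) gives the bis(1-hydroxyethyl) compound 1-{3,5-bis(benzyloxy)-2-[2-(1-hydroxyethyl)-6-methoxyphenoxy]phenyl}ethanol F2 as a mixture of stereoisomers, whose two carbinol centres are removed in the next operation. Dess–Martin periodinane (CH2Cl2, rt) gives the diketone 1-[2-(2-acetyl-4,6-bis(benzyloxy)phenoxy)-3-methoxyphenyl]ethanone F3. Baeyer–Villiger oxidation (mCPBA, cat. TFA, CH2Cl2, rt) gives the diacetate 2-[2-(acetyloxy)-4,6-bis(benzyloxy)phenoxy]-3-methoxyphenyl acetate F4. Methanolysis (K2CO3, MeOH) gives 9.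

**Step 8 (twofold protodecarboxylation of a poorly soluble diacid).** The fallback sets out from 10 and comes back at 14, so no carboxyl group is ever introduced. It is a Perkin reaction (Ac2O, NaOAc, 170 °C). The phenols are first acetylated to the diacetate 2-[2-(acetyloxy)-4,6-bis(benzyloxy)-3-formylphenoxy]-6-formyl-3-methoxyphenyl acetate F5, which forms in the flask. The acetate enolate then undergoes aldol-type condensation with the neighbouring aldehyde, and loss of water gives both unsubstituted pyranone rings of 14 directly.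

## Further compounds

F1 | step 4 | (2-formyl-6-methoxyphenyl)(2,4,6-trimethoxyphenyl)iodonium tosylate | COc1cccc(C=O)c1[I+]c1c(OC)cc(OC)cc1OC.Cc1ccc(S(=O)(=O)[O-])cc1
F2 | step 5 | 1-{3,5-bis(benzyloxy)-2-[2-(1-hydroxyethyl)-6-methoxyphenoxy]phenyl}ethanol (mixture of stereoisomers) | COc1cccc(C(C)O)c1Oc1c(C(C)O)cc(OCc2ccccc2)cc1OCc1ccccc1
F3 | step 5 | 1-[2-(2-acetyl-4,6-bis(benzyloxy)phenoxy)-3-methoxyphenyl]ethanone | COc1cccc(C(C)=O)c1Oc1c(C(C)=O)cc(OCc2ccccc2)cc1OCc1ccccc1
F4 | step 5 | 2-[2-(acetyloxy)-4,6-bis(benzyloxy)phenoxy]-3-methoxyphenyl acetate | COc1cccc(OC(C)=O)c1Oc1c(OC(C)=O)cc(OCc2ccccc2)cc1OCc1ccccc1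
F5 | step 8 | 2-[2-(acetyloxy)-4,6-bis(benzyloxy)-3-formylphenoxy]-6-formyl-3-methoxyphenyl acetate | COc1ccc(C=O)c(OC(C)=O)c1Oc1c(OC(C)=O)c(C=O)c(OCc2ccccc2)cc1OCc1ccccc1
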